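**Strategy**

1. Retrosynthesis, late cuts: the enal and the free primary alcohol are unmasked last from an ethyl ester and a pivalate. The two inner C=C bonds of the tetraenyl side chain are cut by Wittig reactions, back to a tetrahydrofuran-2-carbaldehyde, a formyl-substituted ethylidene phosphorane and geranyl bromide.
2. Retrosynthesis, core cuts: the O–CH2 carbon of the tetrahydrofuran is traced to a lactone carbonyl. The ring bond between the C(CH3)OH carbon and its ring CH2 is cut (samarium diiodide Barbier closure). The bond between the spiro carbon and the ring CH bearing the 3-hydroxypropyl chain is cut (Michael union), leaving an α-acetyl γ-butyrolactone and a (2Z,4E)-dienal ester.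
3. Enabling feature: the spiro carbon (the ring carbon that carries the CH2O of the tetrahydrofuran) is the α-carbon of a masked γ-butyrolactone and of a masked acetyl group, whose carbonyl carbon is the later C(CH3)OH carbon. It is therefore a doubly activated carbon acid. Its neighbour, the ring CH with the hydroxypropyl chain, is the β-carbon of a masked enal whose β-substituent already is the tetrasubstituted C=C(CH3)–C(=O) unit.
4. Forward order: the lactone ring is bought; the Michael union closes no ring; the cyclohexane closes directly afterwards by the Barbier reaction; the lactone is reduced to the tetrahydrofuran; the chain is joined by two Wittig reactions; a reduction/oxidation pair finishes.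
5. Stereochemistry: the tetrahydrofuran CH comes from the bought (R)-lactone; the spiro carbon from attack anti to the silyloxymethyl group; the adjacent ring CH from the (R)-diphenylprolinol silyl ether; the carbinol from samarium chelation; the tetrasubstituted alkene from a (Z)-enol triflate coupled with retention; the triene from (E)-geranyl bromide and two E-selective Wittig reactions.

Key step: step 7

Remark: the sense of induction of the amine catalyst in step 7 is taken from the usual shielding model of diarylprolinol silyl ether iminium ions; metal enolates, iminium and oxocarbenium ions and organosamarium or aluminium species are treated as mechanism and are not numbered. TBDPS = tert-butyldiphenylsilyl.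

**Route**

Step 1
Reactants: 1 (R)-5-(hydroxymethyl)dihydrofuran-2(3H)-one
Product: 2 (R)-5-(TBDPS-oxymethyl)dihydrofuran-2(3H)-one
Conditions: TBDPSCl, imidazole, DMF, 0 °C → rt
Reagents that add atoms: tert-butyl(chloro)diphenylsilane, CC(C)(C)[Si](Cl)(c1ccccc1)c1ccccc1
Why: Imidazole-promoted silylation of a primary alcohol, which leaves the stereocentre untouched; the diphenyl silyl ether is chosen because it has to survive BF3·OEt2 in step 12 and adds bulk for the facial control of step 7.

Step 2
Reactants: 2 (R)-5-(TBDPS-oxymethyl)dihydrofuran-2(3H)-one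
Product: 3 (5R)-3-acetyl-5-(TBDPS-oxymethyl)dihydrofuran-2(3H)-one (C-3 epimers and enol)
Conditions: LiN(SiMe3)2 (2.2 equiv), THF, −78 °C; 1-acetylimidazole, −78 → 0 °C; aq NH4Cl
Reagents that add atoms: 1-acetylimidazole, CC(=O)n1ccnc1
Why: Crossed Claisen C-acylation of the lactone lithium enolate by an acyl imidazole, the second equivalent of base taking up the more acidic product; the new C-3 centre forms as a mixture, which does not matter because it is planar again in the enol that reacts in step 7.

Step 3
Reactants: 4 diethyl methylmalonate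
Product: 5 ethyl hydrogen methylmalonate (3-ethoxy-2-methyl-3-oxopropanoic acid)
Conditions: KOH (1.0 equiv), EtOH, rt; aq HCl
Reagents that add atoms: potassium hydroxide, [K+].[OH-]
Why: Half saponification of a malonic diester, which stops after one ester because the carboxylate formed deactivates the second one.

Step 4
Reactants: 5 ethyl hydrogen methylmalonate; 6 3-chloropropanoyl chloride
Product: 8 ethyl 5-chloro-2-methyl-3-oxopentanoate, via acylated malonic half ester 7 (not isolated)
Conditions: n-BuLi (2.0 equiv), THF, −78 → −10 °C; 6, −78 °C; aq HCl, rt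
Reagents that add atoms: none
Why: C-Acylation of the dilithio dianion of a malonic half ester by an acid chloride, followed by decarboxylation of the β-keto acid on acidification (malonic half-ester synthesis of β-keto esters); the low temperature and the absence of an amine base keep the 3-chloropropanoyl unit from losing HCl, and the racemic C-2 centre disappears in step 5.

Step 5
Reactants: 8 ethyl 5-chloro-2-methyl-3-oxopentanoate
Product: 9 ethyl (Z)-5-chloro-2-methyl-3-(trifluoromethylsulfonyloxy)pent-2-enoate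
Conditions: LiN(SiMe3)2 (1.05 equiv), Et2O, −78 °C; Tf2O, −78 → 0 °C
Reagents that add atoms: trifluoromethanesulfonic anhydride, O=S(=O)(OS(=O)(=O)C(F)(F)F)C(F)(F)F
Why: Enol triflation (O-sulfonylation) of the lithium enolate, in which lithium bridges the enolate oxygen and the ester carbonyl so that OTf ends cis to CO2Et and fixes the geometry of the later tetrasubstituted alkene; complete deprotonation at C-2 leaves no free base to eliminate HCl.

Step 6
Reactants: 9 (Z)-enol triflate; 10 (E)-3,3-diethoxyprop-1-enylboronic acid pinacol ester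
Product: 12 ethyl (2Z,4E)-3-(2-chloroethyl)-2-methyl-6-oxohexa-2,4-dienoate, via diethyl acetal 11 (not isolated)
Conditions: Pd(PPh3)4 (5 mol %), K3PO4, 1,4-dioxane/H2O, 50 °C; then 1 M HCl, THF, rt
Reagents that add atoms: water, O
Why: Suzuki–Miyaura coupling of an enol triflate with an alkenylboronate runs with retention at both sp2 carbons and leaves the primary alkyl chloride alone, and acid hydrolysis of the acetal then frees the (E)-enal.

Step 7
Reactants: 3 acetyl lactone; 12 dienal ester
Product: 13 Michael adduct, ethyl (2Z,4R)-4-[(3R,5R)-3-acetyl-5-(TBDPS-oxymethyl)-2-oxooxolan-3-yl]-3-(2-chloroethyl)-2-methyl-6-oxohex-2-enoate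
Conditions: (R)-2-[diphenyl(trimethylsilyloxy)methyl]pyrrolidine (20 mol %), PhCO2H (20 mol %), toluene, 0 °C → rt
Reagents that add atoms: none
Why: The secondary amine condenses with dienal 12 to an (E)-iminium ion, the enol of acetyl lactone 3 adds to its β-carbon, and hydrolysis of the enamine so formed releases aldehyde 13 and the amine, so that the lactone α-carbon (the later spiro carbon) becomes bonded to the former β-carbon of the dienal (the later ring CH with the hydroxypropyl chain). The closest known reaction type is the diarylprolinol silyl ether-catalysed Michael addition of α-substituted cyclic β-keto esters and α-acyl lactones to enals, which builds a quaternary carbon next to a tertiary one; a β-substituent that is a fully substituted alkenyl ester has not been tried but changes neither the bond formed nor the substrate class. No ring is closed in this step. The quaternary carbon is controlled by the substrate, since the bulky silyloxymethyl group at C-5 covers one face of the planar enol and the iminium ion approaches anti to it, leaving the acetyl group cis to that substituent; the methine is controlled by the catalyst, whose diphenyl(silyloxy)methyl arm shields one face of the iminium ion, and the usual shielding model assigns the (R)-amine to the (R)-methine needed here. The step needs addition at the β-carbon (1,4) and not at the δ-carbon (1,6), and only one addition: the δ-carbon is fully substituted and carries the ester, which disfavours both positive charge and attack there, and the product has no hydrogen left on the quaternary carbon, so it cannot react a second time. The primary chloride, the (Z)-tetrasubstituted enoate and the silyl ether are inert to the amine and benzoic acid.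

Step 8
Reactants: 13 Michael adduct
Product: 14 terminal alkene, ethyl (2Z,4R)-4-[(3R,5R)-3-acetyl-5-(TBDPS-oxymethyl)-2-oxooxolan-3-yl]-3-(2-chloroethyl)-2-methylhepta-2,6-dienoate
Conditions: CH2I2, Zn, Ti(OiPr)4, THF, rt
Reagents that add atoms: diiodomethane, ICI
Why: Takai-type methylenation with the gem-dimetallic reagent from CH2I2 and zinc, which with Ti(OiPr)4 converts aldehydes but not ketones, lactones or esters and is not basic, so that neither retro-Michael cleavage nor aldol closure of the acetyl group onto the aldehyde can start.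

Step 9
Reactants: 14 chloro alkene
Product: 15 iodo ketone, the 3-(2-iodoethyl) analogue of 14
Conditions: NaI, 2-butanone, 70 °C, dark
Reagents that add atoms: sodium iodide, [Na+].[I-]
Why: Finkelstein exchange (SN2 at the primary carbon) driven by precipitation of NaCl; under these neutral conditions the quaternary β-dicarbonyl unit has no acidic hydrogen to lose.

Step 10
Reactants: 15 iodo ketone
Product: 16 spiro hydroxy lactone, ethyl (2Z)-2-[(3R,5R,6S,10R)-3-(TBDPS-oxymethyl)-6-hydroxy-6-methyl-1-oxo-10-(prop-2-enyl)-2-oxaspiro[4.5]decan-9-ylidene]propanoate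
Conditions: SmI2 (2.5 equiv), THF, −78 → 0 °C; aq NH4Cl
Reagents that add atoms: none
Why: Samarium Barbier cyclisation of an ω-iodoalkyl β-keto ester, in which two single-electron transfers join the CH2I carbon to the acetyl carbonyl carbon in a 6-exo-trig closure, and trivalent samarium held between the ketone oxygen and the lactone carbonyl oxygen places the new OH cis to the lactone carbonyl, which is the (S)-carbinol of the target; without HMPA or a proton source the enoate and the terminal alkene should stay untouched, and the ester carbonyl lies trans to the iodoethyl arm and is out of reach.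

Step 11
Reactants: 16 spiro hydroxy lactone
Product: 17 lactol (C-1 anomers), the 1-hydroxy-2-oxaspiro[4.5]decane corresponding to 16
Conditions: iBu2AlH (2.5 equiv), CH2Cl2, −78 °C; aq KNaC4H4O6
Reagents that add atoms: none
Why: Partial reduction of a lactone to the lactol by iBu2AlH at −78 °C, where the tetrahedral aluminium hemiacetal survives until work-up; the γ-lactone, activated by the neighbouring aluminium alkoxide of the tertiary alcohol, should react ahead of the twisted tetrasubstituted ethyl enoate, and the new anomeric centre is removed in step 12.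

Step 12
Reactants: 17 lactol
Product: 18 spiro tetrahydrofuran, ethyl (2Z)-2-[(3R,5S,6S,10R)-3-(TBDPS-oxymethyl)-6-hydroxy-6-methyl-10-(prop-2-enyl)-2-oxaspiro[4.5]decan-9-ylidene]propanoate
Conditions: Et3SiH (10 equiv), BF3·OEt2, CH2Cl2, −78 → −40 °C
Reagents that add atoms: none
Why: Ionic hydrogenation of a lactol, in which BF3 ionises the hemiacetal to the cyclic oxocarbenium ion and Et3SiH delivers hydride, turning the anomeric carbon into the CH2 of the tetrahydrofuran; the large excess of silane and the low temperature are meant to outrun capture of the cation by the pendant alkene and loss of the silyl ether.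

Step 13
Reactants: 18 spiro tetrahydrofuran
Product: 20 primary alcohol with a 3-hydroxypropyl chain at C-10 (otherwise as 18), via alkyl-9-BBN adduct 19 (not isolated)
Conditions: 9-BBN (3 equiv), THF, 0 °C → rt; H2O2, aq NaOH, 0 °C
Reagents that add atoms: hydrogen peroxide, OO
Why: Hydroboration–oxidation with 9-BBN is anti-Markovnikov at the monosubstituted alkene and leaves the tetrasubstituted ester-bearing alkene alone; no stereocentre is formed.

Step 14
Reactants: 20 primary alcohol
Product: 21 pivalate, the 10-[3-(pivaloyloxy)propyl] analogue of 20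
Conditions: PivCl, pyridine, CH2Cl2, 0 °C
Reagents that add atoms: pivaloyl chloride, CC(C)(C)C(=O)Cl
Why: Acylation of the primary alcohol only, the hindered tertiary alcohol being inert at 0 °C; the pivalate withstands fluoride, periodinane and ylides and is cleaved by the hydride of step 19.

Step 15
Reactants: 21 pivalate
Product: 22 hydroxymethyl tetrahydrofuran, ethyl (2Z)-2-[(3R,5S,6S,10R)-6-hydroxy-3-(hydroxymethyl)-6-methyl-10-[3-(pivaloyloxy)propyl]-2-oxaspiro[4.5]decan-9-ylidene]propanoate
Conditions: Bu4NF, AcOH, THF, rt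
Reagents that add atoms: none
Why: Fluoride-induced cleavage of the Si–O bond, buffered with acetic acid so that the alkoxide formed cannot attack the esters.

Step 16
Reactants: 22 hydroxymethyl tetrahydrofuran
Product: 23 core aldehyde, the 3-formyl analogue of 22
Conditions: Dess–Martin periodinane, CH2Cl2, 0 °C → rt
Reagents that add atoms: none
Why: Dess–Martin oxidation of a primary alcohol to the aldehyde under near-neutral conditions, which leaves the tertiary alcohol alone and should not epimerise the α-alkoxy stereocentre.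

Step 17
Reactants: 23 core aldehyde; 24 2-(triphenylphosphoranylidene)propanal
Product: 25 (E)-2-methyl enal, the 3-[(E)-2-methyl-3-oxoprop-1-enyl] analogue of 23
Conditions: toluene, 70 °C
Reagents that add atoms: none
Why: Wittig olefination with a stabilised ylide, E-selective through reversible oxaphosphetane formation; the conjugated, α-branched product enal is much less electrophilic than 23, so a second homologation should not follow.

Step 18
Reactants: 25 (E)-2-methyl enal; 26 geranyl bromide
Product: 29 full (1E,3E,5E)-triene bearing ethyl ester and pivalate, via geranyltributylphosphonium bromide 27 (not isolated), via tributylphosphonium ylide 28 (not isolated)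
Conditions: PBu3, THF, rt; NaN(SiMe3)2, −78 °C; then 25 (0.3 equiv), −78 → 0 °C
Reagents that add atoms: none
Why: Wittig olefination with an allylic trialkylphosphonium ylide, a semi-stabilised ylide known to give (E)-alkenes with high selectivity; the (E)-alkene of the geranyl unit is kept, the esters do not react, and the excess of ylide allows for deprotonation of the tertiary alcohol.

Step 19
Reactants: 29 triene ester pivalate
Product: 30 allylic alcohol diol, (2Z)-2-[(3R,5S,6S,10R)-6-hydroxy-10-(3-hydroxypropyl)-6-methyl-3-[(1E,3E,5E)-2,6,10-trimethylundeca-1,3,5,9-tetraenyl]-2-oxaspiro[4.5]decan-9-ylidene]propan-1-ol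
Conditions: iBu2AlH (6 equiv), CH2Cl2, −78 → −20 °C; aq KNaC4H4O6
Reagents that add atoms: none
Why: 1,2-Reduction of the enoate to the allylic alcohol by iBu2AlH with simultaneous reductive cleavage of the pivalate; alkene geometries and stereocentres are not touched.

Step 20
Reactants: 30 allylic alcohol diol
Product: 31 target CNP0220216.1
Conditions: MnO2, CH2Cl2, rt, dark
Reagents that add atoms: none
Why: MnO2 oxidises only the allylic alcohol, so the saturated primary and the tertiary alcohol remain, and exclusion of light protects the triene from E/Z isomerisation.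

**Compound list**

1 | (R)-5-(hydroxymethyl)dihydrofuran-2(3H)-one | OC[C@H]1CCC(=O)O1 | starting material
2 | (R)-5-(TBDPS-oxymethyl)dihydrofuran-2(3H)-one | CC(C)(C)[Si](c1ccccc1)(c1ccccc1)OC[C@H]1CCC(=O)O1 | intermediate
3 | (5R)-3-acetyl-5-(TBDPS-oxymethyl)dihydrofuran-2(3H)-one (C-3 epimers and enol) | CC(C)(C)[Si](c1ccccc1)(c1ccccc1)OC[C@H]1CC(C(C)=O)C(=O)O1 | intermediate
4 | diethyl methylmalonate | CCOC(=O)C(C)C(=O)OCC | starting material
5 | ethyl hydrogen methylmalonate | CCOC(=O)C(C)C(=O)O | intermediate
6 | 3-chloropropanoyl chloride | O=C(Cl)CCCl | starting material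
7 | 2-(3-chloropropanoyl)-3-ethoxy-2-methyl-3-oxopropanoic acid (not isolated) | CCOC(=O)C(C)(C(=O)O)C(=O)CCCl | intermediate
8 | ethyl 5-chloro-2-methyl-3-oxopentanoate | CCOC(=O)C(C)C(=O)CCCl | intermediate
9 | ethyl (Z)-5-chloro-2-methyl-3-(trifluoromethylsulfonyloxy)pent-2-enoate | CCOC(=O)/C(C)=C(\OS(=O)(=O)C(F)(F)F)CCCl | intermediate
10 | (E)-2-(3,3-diethoxyprop-1-enyl)-4,4,5,5-tetramethyl-1,3,2-dioxaborolane | CCOC(OCC)/C=C/B1OC(C)(C)C(C)(C)O1 | starting material
11 | ethyl (2Z,4E)-3-(2-chloroethyl)-6,6-diethoxy-2-methylhexa-2,4-dienoate (not isolated) | CCOC(=O)/C(C)=C(CCCl)\C=C\C(OCC)OCC | intermediate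
12 | ethyl (2Z,4E)-3-(2-chloroethyl)-2-methyl-6-oxohexa-2,4-dienoate | CCOC(=O)/C(C)=C(CCCl)\C=C\C=O | intermediate
13 | ethyl (2Z,4R)-4-[(3R,5R)-3-acetyl-5-(TBDPS-oxymethyl)-2-oxooxolan-3-yl]-3-(2-chloroethyl)-2-methyl-6-oxohex-2-enoate | CC(C)(C)[Si](c1ccccc1)(c1ccccc1)OC[C@H]1C[C@@](C(C)=O)(C(=O)O1)[C@H](CC=O)/C(CCCl)=C(/C)C(=O)OCC | intermediate
14 | ethyl (2Z,4R)-4-[(3R,5R)-3-acetyl-5-(TBDPS-oxymethyl)-2-oxooxolan-3-yl]-3-(2-chloroethyl)-2-methylhepta-2,6-dienoate | CC(C)(C)[Si](c1ccccc1)(c1ccccc1)OC[C@H]1C[C@@](C(C)=O)(C(=O)O1)[C@H](CC=C)/C(CCCl)=C(/C)C(=O)OCC | intermediate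
15 | ethyl (2Z,4R)-4-[(3R,5R)-3-acetyl-5-(TBDPS-oxymethyl)-2-oxooxolan-3-yl]-3-(2-iodoethyl)-2-methylhepta-2,6-dienoate | CC(C)(C)[Si](c1ccccc1)(c1ccccc1)OC[C@H]1C[C@@](C(C)=O)(C(=O)O1)[C@H](CC=C)/C(CCI)=C(/C)C(=O)OCC | intermediate
16 | ethyl (2Z)-2-[(3R,5R,6S,10R)-3-(TBDPS-oxymethyl)-6-hydroxy-6-methyl-1-oxo-10-(prop-2-enyl)-2-oxaspiro[4.5]decan-9-ylidene]propanoate | CC(C)(C)[Si](c1ccccc1)(c1ccccc1)OC[C@H]1C[C@@]2(C(=O)O1)[C@H](CC=C)/C(=C(/C)C(=O)OCC)CC[C@]2(C)O | intermediate
17 | ethyl (2Z)-2-[(3R,5R,6S,10R)-3-(TBDPS-oxymethyl)-1,6-dihydroxy-6-methyl-10-(prop-2-enyl)-2-oxaspiro[4.5]decan-9-ylidene]propanoate (C-1 anomers) | CC(C)(C)[Si](c1ccccc1)(c1ccccc1)OC[C@H]1C[C@@]2(C(O)O1)[C@H](CC=C)/C(=C(/C)C(=O)OCC)CC[C@]2(C)O | intermediate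
18 | ethyl (2Z)-2-[(3R,5S,6S,10R)-3-(TBDPS-oxymethyl)-6-hydroxy-6-methyl-10-(prop-2-enyl)-2-oxaspiro[4.5]decan-9-ylidene]propanoate | CC(C)(C)[Si](c1ccccc1)(c1ccccc1)OC[C@H]1C[C@@]2(CO1)[C@H](CC=C)/C(=C(/C)C(=O)OCC)CC[C@]2(C)O | intermediate
19 | alkylborane from 18 with 9-borabicyclo[3.3.1]nonan-9-yl at the chain terminus (not isolated) | CC(C)(C)[Si](c1ccccc1)(c1ccccc1)OC[C@H]1C[C@@]2(CO1)[C@H](CCCB1C3CCCC1CCC3)/C(=C(/C)C(=O)OCC)CC[C@]2(C)O | intermediate
20 | ethyl (2Z)-2-[(3R,5S,6S,10R)-3-(TBDPS-oxymethyl)-6-hydroxy-10-(3-hydroxypropyl)-6-methyl-2-oxaspiro[4.5]decan-9-ylidene]propanoate | CC(C)(C)[Si](c1ccccc1)(c1ccccc1)OC[C@H]1C[C@@]2(CO1)[C@H](CCCO)/C(=C(/C)C(=O)OCC)CC[C@]2(C)O | intermediate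
21 | ethyl (2Z)-2-[(3R,5S,6S,10R)-3-(TBDPS-oxymethyl)-6-hydroxy-6-methyl-10-[3-(pivaloyloxy)propyl]-2-oxaspiro[4.5]decan-9-ylidene]propanoate | CC(C)(C)[Si](c1ccccc1)(c1ccccc1)OC[C@H]1C[C@@]2(CO1)[C@H](CCCOC(=O)C(C)(C)C)/C(=C(/C)C(=O)OCC)CC[C@]2(C)O | intermediate
22 | ethyl (2Z)-2-[(3R,5S,6S,10R)-6-hydroxy-3-(hydroxymethyl)-6-methyl-10-[3-(pivaloyloxy)propyl]-2-oxaspiro[4.5]decan-9-ylidene]propanoate | OC[C@H]1C[C@@]2(CO1)[C@H](CCCOC(=O)C(C)(C)C)/C(=C(/C)C(=O)OCC)CC[C@]2(C)O | intermediate
23 | ethyl (2Z)-2-[(3R,5S,6S,10R)-3-formyl-6-hydroxy-6-methyl-10-[3-(pivaloyloxy)propyl]-2-oxaspiro[4.5]decan-9-ylidene]propanoate | O=C[C@H]1C[C@@]2(CO1)[C@H](CCCOC(=O)C(C)(C)C)/C(=C(/C)C(=O)OCC)CC[C@]2(C)O | intermediate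
24 | 2-(triphenylphosphoranylidene)propanal | CC(C=O)=P(c1ccccc1)(c1ccccc1)c1ccccc1 | starting material
25 | ethyl (2Z)-2-[(3R,5S,6S,10R)-6-hydroxy-6-methyl-3-[(E)-2-methyl-3-oxoprop-1-enyl]-10-[3-(pivaloyloxy)propyl]-2-oxaspiro[4.5]decan-9-ylidene]propanoate | O=C/C(C)=C/[C@H]1C[C@@]2(CO1)[C@H](CCCOC(=O)C(C)(C)C)/C(=C(/C)C(=O)OCC)CC[C@]2(C)O | intermediate
26 | geranyl bromide, (E)-1-bromo-3,7-dimethylocta-2,6-diene | CC(C)=CCC/C(C)=C/CBr | starting material
27 | (E)-geranyltributylphosphonium bromide (not isolated) | CC(C)=CCC/C(C)=C/C[P+](CCCC)(CCCC)CCCC.[Br-] | intermediate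
28 | tributyl[(E)-3,7-dimethylocta-2,6-dienylidene]phosphorane (not isolated) | CC(C)=CCC/C(C)=C/C=P(CCCC)(CCCC)CCCC | intermediate
29 | ethyl (2Z)-2-[(3R,5S,6S,10R)-6-hydroxy-6-methyl-10-[3-(pivaloyloxy)propyl]-3-[(1E,3E,5E)-2,6,10-trimethylundeca-1,3,5,9-tetraenyl]-2-oxaspiro[4.5]decan-9-ylidene]propanoate | CC(C)=CCC/C(C)=C/C=C/C(C)=C/[C@H]1C[C@@]2(CO1)[C@H](CCCOC(=O)C(C)(C)C)/C(=C(/C)C(=O)OCC)CC[C@]2(C)O | intermediate
30 | (2Z)-2-[(3R,5S,6S,10R)-6-hydroxy-10-(3-hydroxypropyl)-6-methyl-3-[(1E,3E,5E)-2,6,10-trimethylundeca-1,3,5,9-tetraenyl]-2-oxaspiro[4.5]decan-9-ylidene]propan-1-ol | CC(C)=CCC/C(C)=C/C=C/C(C)=C/[C@H]1C[C@@]2(CO1)[C@H](CCCO)/C(=C(/C)CO)CC[C@]2(C)O | intermediate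
31 | CNP0220216.1, (2Z)-2-[(3R,5S,6S,10R)-6-hydroxy-10-(3-hydroxypropyl)-6-methyl-3-[(1E,3E,5E)-2,6,10-trimethylundeca-1,3,5,9-tetraenyl]-2-oxaspiro[4.5]decan-9-ylidene]propanal | CC(C)=CCC/C(C)=C/C=C/C(C)=C/[C@H]1C[C@@]2(CO1)[C@H](CCCO)/C(=C(/C)C=O)CC[C@]2(C)O | target

**Step count**

Total: 20 steps. Longest linear sequence: 18 steps (from 4 to 31, steps 3 to 20).

**Steps most likely to fail**

Step 7 (Michael union). The hindered β-carbon may react slowly, so that reversal of the addition, aldol closure of the acetyl group onto the new aldehyde, or a mismatch between catalyst and substrate control could erode conversion and selectivity at the methine. The fallback sets out from 12 and 3 and returns at 13; it forms the same C–C bond by allylic substitution instead of conjugate addition. Reduction of 12 (NaBH4, CeCl3·7H2O, MeOH, Luche conditions) should give the dienol ester F1, and methyl chloroformate with pyridine the allylic methyl carbonate F2. Iridium-catalysed branched-selective allylic alkylation of 3 with F2 ([Ir(cod)Cl]2, a BINOL-derived phosphoramidite of the appropriate handedness, LiOtBu, THF) should give the vinyl lactone F3, with the ligand controlling the methine and the silyloxymethyl group the quaternary carbon. Rhodium-catalysed hydroboration with catecholborane (Rh(PPh3)3Cl), which spares the ketone, followed by NaBO3 should give the primary alcohol F4, and Dess–Martin oxidation leads back to 13.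

Step 10 (Barbier closure). The ketyl or the primary radical may be captured by the terminal alkene (5-exo or 6-exo cyclisation), or the carbon–iodine bond may be reduced before the ring closes. The fallback sets out from 13 and returns at 16; it inverts the order of methylenation and ring closure so that no alkene is present during the electron-transfer step. Acetalisation of the aldehyde alone (HC(OMe)3, PPTS, MeOH) should give the dimethyl acetal F5, NaI in 2-butanone the iodo acetal F6, and SmI2 in THF the spiro hydroxy lactone acetal F7. Aqueous acid should release the hydroxy aldehyde F8, which may rest as its lactol with the tertiary hydroxyl, and Wittig methylenation with excess Ph3P=CH2 then gives 16.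

Step 11 (lactone to lactol). Chemoselectivity may be lost, by hydride transfer to the ethyl enoate or by over-reduction of the lactol to the diol. The fallback sets out from 16 and returns at 21; it replaces the aluminium hydride by a dialkylborane that reduces γ-lactones to lactols, does not touch esters and hydroborates the vinyl group in the same operation. Disiamylborane (excess, THF, 0 °C → rt) followed by NaBO3 should give the lactol diol F9, and PivCl with pyridine at 0 °C the lactol pivalate F10. Ionic hydrogenation (Et3SiH, BF3·OEt2, −78 °C) then gives 21, with no alkene left to intercept the oxocarbenium ion.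

**Further compounds**

F1 | step 7 | ethyl (2Z,4E)-3-(2-chloroethyl)-6-hydroxy-2-methylhexa-2,4-dienoate | CCOC(=O)/C(C)=C(CCCl)\C=C\CO
F2 | step 7 | ethyl (2Z,4E)-3-(2-chloroethyl)-6-(methoxycarbonyloxy)-2-methylhexa-2,4-dienoate | CCOC(=O)/C(C)=C(CCCl)\C=C\COC(=O)OC
F3 | step 7 | ethyl (2Z,4R)-4-[(3R,5R)-3-acetyl-5-(TBDPS-oxymethyl)-2-oxooxolan-3-yl]-3-(2-chloroethyl)-2-methylhexa-2,5-dienoate | CC(C)(C)[Si](c1ccccc1)(c1ccccc1)OC[C@H]1C[C@@](C(C)=O)(C(=O)O1)[C@H](C=C)/C(CCCl)=C(/C)C(=O)OCC
F4 | step 7 | ethyl (2Z,4R)-4-[(3R,5R)-3-acetyl-5-(TBDPS-oxymethyl)-2-oxooxolan-3-yl]-3-(2-chloroethyl)-6-hydroxy-2-methylhex-2-enoate | CC(C)(C)[Si](c1ccccc1)(c1ccccc1)OC[C@H]1C[C@@](C(C)=O)(C(=O)O1)[C@H](CCO)/C(CCCl)=C(/C)C(=O)OCC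
F5 | step 10 | ethyl (2Z,4R)-4-[(3R,5R)-3-acetyl-5-(TBDPS-oxymethyl)-2-oxooxolan-3-yl]-3-(2-chloroethyl)-6,6-dimethoxy-2-methylhex-2-enoate | CC(C)(C)[Si](c1ccccc1)(c1ccccc1)OC[C@H]1C[C@@](C(C)=O)(C(=O)O1)[C@H](CC(OC)OC)/C(CCCl)=C(/C)C(=O)OCC
F6 | step 10 | ethyl (2Z,4R)-4-[(3R,5R)-3-acetyl-5-(TBDPS-oxymethyl)-2-oxooxolan-3-yl]-3-(2-iodoethyl)-6,6-dimethoxy-2-methylhex-2-enoate | CC(C)(C)[Si](c1ccccc1)(c1ccccc1)OC[C@H]1C[C@@](C(C)=O)(C(=O)O1)[C@H](CC(OC)OC)/C(CCI)=C(/C)C(=O)OCC
F7 | step 10 | ethyl (2Z)-2-[(3R,5R,6S,10R)-3-(TBDPS-oxymethyl)-10-(2,2-dimethoxyethyl)-6-hydroxy-6-methyl-1-oxo-2-oxaspiro[4.5]decan-9-ylidene]propanoate | CC(C)(C)[Si](c1ccccc1)(c1ccccc1)OC[C@H]1C[C@@]2(C(=O)O1)[C@H](CC(OC)OC)/C(=C(/C)C(=O)OCC)CC[C@]2(C)O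
F8 | step 10 | ethyl (2Z)-2-[(3R,5R,6S,10R)-3-(TBDPS-oxymethyl)-6-hydroxy-6-methyl-1-oxo-10-(2-oxoethyl)-2-oxaspiro[4.5]decan-9-ylidene]propanoate | CC(C)(C)[Si](c1ccccc1)(c1ccccc1)OC[C@H]1C[C@@]2(C(=O)O1)[C@H](CC=O)/C(=C(/C)C(=O)OCC)CC[C@]2(C)O
F9 | step 11 | ethyl (2Z)-2-[(3R,5R,6S,10R)-3-(TBDPS-oxymethyl)-1,6-dihydroxy-10-(3-hydroxypropyl)-6-methyl-2-oxaspiro[4.5]decan-9-ylidene]propanoate (C-1 anomers) | CC(C)(C)[Si](c1ccccc1)(c1ccccc1)OC[C@H]1C[C@@]2(C(O)O1)[C@H](CCCO)/C(=C(/C)C(=O)OCC)CC[C@]2(C)O
F10 | step 11 | ethyl (2Z)-2-[(3R,5R,6S,10R)-3-(TBDPS-oxymethyl)-1,6-dihydroxy-6-methyl-10-[3-(pivaloyloxy)propyl]-2-oxaspiro[4.5]decan-9-ylidene]propanoate (C-1 anomers) | CC(C)(C)[Si](c1ccccc1)(c1ccccc1)OC[C@H]1C[C@@]2(C(O)O1)[C@H](CCCOC(=O)C(C)(C)C)/C(=C(/C)C(=O)OCC)CC[C@]2(C)O
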